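**Plan**

1. Numbering (eunicellane): tetrahydrofuran O1/C2/C1/C10/C9; cyclohexane C1, C10–C14; nine-membered bridge C3–C8 with Z-C6=C7; lactone O3–C17(=O)–C15–C14; acetate on C11.
2. Cuts: C3–C4 together with the lactone O3–C17 bond (one event); then O1–C2 (oxypalladation), C1–C2 (conjugate addition) and C9–C10 (Morita–Baylis–Hillman); the cyclohexenone is cut to an aldehyde and methyl vinyl ketone.
3. Enabling feature: C3 is a tertiary carbinol carbon α to the ring-ether carbon C2, it ends the C4–C8 bridge and it carries the lactone oxygen, six bonds from acyl carbon C17. As a methyl ketone it accepts a C4 carbanion, and the C3 alkoxide then sits next to the C17 imide, so oxonene, C3 stereocentre and seven-membered lactone form together and the auxiliary leaves.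
4. Forward order: cyclohexenone → C9–C10 coupling with the Z-aldehyde → C1 propenyl → tetrahydrofuran → C11 carbinol and acetate → methyl ketone and iodide → oxonene plus lactone in the last step.
5. Stereochemistry: C15 from the oxazolidinone; C14 from the amine catalyst; C9 from the chiral diol; C1 and C10 by substrate control; C2 by equilibration; C11 by axial attack on the convex face; Z-C6=C7 from the [2,3]-Wittig–Still step; C3 in the key step.

Key step: step 17

Assumption: in step 9 the antipode of the chiral diol is the one whose sense with cyclohex-2-enone gives the 9S carbinol. Commercial 1-propenylmagnesium bromide is an E/Z mixture; both isomers should converge on 15.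

**Route**

Step 1
Reactants: 1 (S)-4-benzyl-3-propanoyl-1,3-oxazolidin-2-one
Product: 2 (S)-4-benzyl-3-[(R)-2-methylpent-4-enoyl]-1,3-oxazolidin-2-one
Conditions: NaHMDS, THF, −78 °C; allyl iodide, −78 → −45 °C
Reagents that add atoms: allyl iodide, C=CCI
Why: Evans alkylation: the chelated Z-sodium enolate is allylated on the face away from the benzyl group, which should set C15 as R.

Step 2
Reactants: 2 allylated imide
Product: 3 (S)-4-benzyl-3-[(R)-2-methyl-4-oxobutanoyl]-1,3-oxazolidin-2-one
Conditions: O3, CH2Cl2, −78 °C; then PPh3, −78 °C → rt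
Reagents that add atoms: ozone, [O-][O+]=O
Why: Ozonolysis with reductive work-up cleaves only the terminal alkene and leaves the imide and C15 untouched.

Step 3
Reactants: 3 aldehyde
Product: 4 (S)-4-benzyl-3-[(2R,3S)-3-formyl-2-methyl-6-oxoheptanoyl]-1,3-oxazolidin-2-one
Conditions: methyl vinyl ketone (1.5 equiv), (S)-2-[methoxy(diphenyl)methyl]pyrrolidine (5 mol %), ethyl 3,4-dihydroxybenzoate (20 mol %), CHCl3, 4 °C
Reagents that add atoms: methyl vinyl ketone, C=CC(C)=O
Why: Enamine-catalysed Michael addition of an aldehyde to an enone: the E-enamine is attacked on the face away from the diaryl(methoxy)methyl group, which should set C14 under catalyst control.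

Step 4
Reactants: 4 keto aldehyde
Product: 5 (S)-4-benzyl-3-{(R)-2-[(R)-4-oxocyclohex-2-en-1-yl]propanoyl}-1,3-oxazolidin-2-one
Conditions: Bn2NH·CF3CO2H (0.3 equiv), toluene, 50 °C
Reagents that add atoms: none
Why: Intramolecular aldol condensation through the iminium ion of the aldehyde: only the ketone methyl group can close a six-membered ring, and the mild ammonium salt spares the imide and limits enolisation at C14.

Step 5
Reactants: 6 3-[(tert-butyldimethylsilyl)oxy]propanal
Product: 7 (±)-5-[(tert-butyldimethylsilyl)oxy]-2-methylpent-1-en-3-ol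
Conditions: isopropenylmagnesium bromide, THF, −78 → 0 °C; aq. NH4Cl
Reagents that add atoms: isopropenylmagnesium bromide, C=C(C)[Mg]Br
Why: Grignard addition to an aldehyde; the carbinol centre is destroyed in step 7, so the racemate serves.

Step 6
Reactants: 7 allylic alcohol
Product: 8 (±)-tributyl[({5-[(tert-butyldimethylsilyl)oxy]-2-methylpent-1-en-3-yl}oxy)methyl]stannane
Conditions: KH, THF, 0 °C; Bu3SnCH2I, rt
Reagents that add atoms: (iodomethyl)tributylstannane, CCCC[Sn](CCCC)(CCCC)CI
Why: Williamson etherification of the potassium alkoxide with the iodomethylstannane.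

Step 7
Reactants: 8 stannylmethyl ether
Product: 10 (Z)-6-[(tert-butyldimethylsilyl)oxy]-3-methylhex-3-en-1-ol, via lithiomethyl ether 9 (not isolated)
Conditions: n-BuLi, THF, −78 °C; aq. NH4Cl
Reagents that add atoms: none
Why: Tin–lithium exchange and [2,3]-Wittig–Still rearrangement: in the envelope transition state the CH2CH2OTBS group sits pseudo-axial to avoid A(1,2) strain with the 2-methyl group, which should give the Z-trisubstituted C6=C7 alkene.

Step 8
Reactants: 10 homoallylic alcohol
Product: 11 (Z)-6-[(tert-butyldimethylsilyl)oxy]-3-methylhex-3-enal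
Conditions: Dess–Martin periodinane, NaHCO3, CH2Cl2, 0 °C; used at once
Reagents that add atoms: none
Why: Buffered Dess–Martin oxidation should give the β,γ-unsaturated aldehyde without migration of the Z double bond.

Step 9
Reactants: 5 enone; 11 aldehyde
Product: 12 (9S)-carbinol, enone 5 carrying CH(OH)CH2C(CH3)=CHCH2CH2OTBS (Z) on the α-carbon C10
Conditions: PEt3 (1 equiv), 3,3′-bis[3,5-bis(trifluoromethyl)phenyl]-5,5′,6,6′,7,7′,8,8′-octahydro-1,1′-bi-2-naphthol (10 mol %), THF, −10 °C
Reagents that add atoms: none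
Why: Catalytic asymmetric Morita–Baylis–Hillman reaction: the phosphonium enolate of 5 adds to 11 inside the hydrogen-bonded pocket of the chiral diol, which should join C9 to C10 and set C9 under catalyst control.

Step 10
Reactants: 12 Morita–Baylis–Hillman alcohol
Product: 14 cis-2,3-disubstituted cyclohexanone (C1 propenyl; C10 hydroxyalkyl), via bis-silylated enol ether 13 (not isolated)
Conditions: TMSCl, Et3N, THF, 0 °C; then 1-propenylmagnesium bromide, CuBr·SMe2 (20 mol %), TMSCl, −78 °C; then 10 % aq. citric acid, 0 °C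
Reagents that add atoms: 1-propenylmagnesium bromide, CC=C[Mg]Br
Why: Copper-catalysed, TMSCl-accelerated conjugate addition: the propenyl group should add to C1 trans to the C14 substituent, and kinetic protonation of the silyl enol ether at C10 anti to the new pseudo-axial C1 group should give the 1,10-cis ketone.

Step 11
Reactants: 14 hydroxy ketone
Product: 15 cis-fused 2-vinyl hexahydroisobenzofuran-4-one (C2 epimers)
Conditions: PdCl2(MeCN)2 (10 mol %), p-benzoquinone (1.5 equiv), THF, rt
Reagents that add atoms: none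
Why: Wacker-type oxidative cyclisation: 5-exo-trig oxypalladation of the C9 hydroxyl onto the propenyl group and β-hydride elimination toward the methyl group should close the cis-fused tetrahydrofuran; the C2 configuration is corrected in step 14.

Step 12
Reactants: 15 bicyclic ketone
Product: 16 C11 tertiary alcohol
Conditions: MeMgBr, CeCl3, THF, −78 °C; aq. NH4Cl
Reagents that add atoms: methylmagnesium bromide, C[Mg]Br
Why: Organocerium 1,2-addition to the only ketone: axial attack from the convex face, anti to the axial C10–C9 bond, should place the methyl group cis to H10 and set C11, while the hindered imide should survive at −78 °C.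

Step 13
Reactants: 16 tertiary alcohol
Product: 17 C11 acetate
Conditions: Ac2O, DMAP, Et3N, CH2Cl2, 40 °C
Reagents that add atoms: acetic anhydride, CC(=O)OC(C)=O
Why: DMAP-catalysed acetylation of the tertiary alcohol.

Step 14
Reactants: 17 vinyl tetrahydrofuran
Product: 19 2-acetyl tetrahydrofuran with the acetyl group trans to C1–C14, via C2-epimeric methyl ketone mixture 18 (not isolated)
Conditions: Pd(quinox)Cl2 (5 mol %), AgSbF6 (12 mol %), aq. t-BuOOH, CH2Cl2, rt; then DBU (0.3 equiv), rt
Reagents that add atoms: tert-butyl hydroperoxide, CC(C)(C)OO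
Why: Ligand-controlled Tsuji–Wacker oxidation should turn the terminal vinyl group into the methyl ketone and leave the trisubstituted alkene alone; DBU then equilibrates the α-alkoxy ketone at C2 to the isomer trans to C1–C14 and cis to the C9 chain.

Step 15
Reactants: 19 silyl ether
Product: 20 primary alcohol (C4–OH)
Conditions: HF·pyridine, pyridine, THF, 0 °C
Reagents that add atoms: none
Why: Buffered fluoride cleavage of the primary silyl ether should spare the imide and the tertiary acetate.

Step 16
Reactants: 20 primary alcohol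
Product: 21 primary iodide (C4–I)
Conditions: I2, PPh3, imidazole, CH2Cl2, 0 °C
Reagents that add atoms: iodine, II
Why: Appel-type iodination of the primary alcohol.

Step 17
Reactants: 21 iodo ketone
Product: 23 target lactone CNP0332402.2, via samarium alkoxide 22 (not isolated)
Conditions: SmI2 (2.5 equiv), HMPA (10 equiv), THF, 0 °C, slow addition of 21 (final 2 mM); then 40 °C
Reagents that add atoms: none
Why: SmI2/HMPA should reduce the primary iodide by two electron transfers to a C4 alkylsamarium, which adds to the C3 methyl ketone; the tertiary Sm(III) alkoxide then attacks the exocyclic imide carbonyl C17 and expels the oxazolidinone. The closest known type is the samarium Barbier cyclisation of iodo ketones, followed by alkoxide acyl transfer from an N-acyloxazolidinone. The oxonene closes 9-exo-trig onto the C3 carbonyl and the lactone closes 7-exo-trig at C17. C3 is controlled by conformation: HMPA-saturated samarium should not chelate O1, so the ketone reacts through the dipole-minimised rotamer with C=O anti to C2–O1, and the tether from C9 (cis to the acetyl group) reaches only the carbonyl face turned toward C9 beneath the ring oxygen. This should place O3 gauche to C1 on the side of the C14 substituent, as the lactone requires, and the methyl group toward O1. The step needs iodide reduction to outrun ketyl formation and C3 to be the only electrophile; C11 is already a tertiary acetate, the imide is inert to the alkylsamarium, and the cis-2,5-tetrahydrofuran and the Z-alkene hold C4 within reach while high dilution suppresses dimers.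

**Compound list**

1 | (S)-4-benzyl-3-propanoyl-1,3-oxazolidin-2-one | CCC(=O)N1[C@@H](Cc2ccccc2)COC1=O | starting material
2 | (S)-4-benzyl-3-[(R)-2-methylpent-4-enoyl]-1,3-oxazolidin-2-one | C=CC[C@@H](C)C(=O)N1[C@@H](Cc2ccccc2)COC1=O | intermediate
3 | (S)-4-benzyl-3-[(R)-2-methyl-4-oxobutanoyl]-1,3-oxazolidin-2-one | O=CC[C@@H](C)C(=O)N1[C@@H](Cc2ccccc2)COC1=O | intermediate
4 | (S)-4-benzyl-3-[(2R,3S)-3-formyl-2-methyl-6-oxoheptanoyl]-1,3-oxazolidin-2-one | O=C[C@@H](CCC(C)=O)[C@@H](C)C(=O)N1[C@@H](Cc2ccccc2)COC1=O | intermediate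
5 | (S)-4-benzyl-3-{(R)-2-[(R)-4-oxocyclohex-2-en-1-yl]propanoyl}-1,3-oxazolidin-2-one | O=C1C=C[C@@H](CC1)[C@@H](C)C(=O)N1[C@@H](Cc2ccccc2)COC1=O | intermediate
6 | 3-[(tert-butyldimethylsilyl)oxy]propanal | O=CCCO[Si](C)(C)C(C)(C)C | starting material
7 | (±)-5-[(tert-butyldimethylsilyl)oxy]-2-methylpent-1-en-3-ol | C=C(C)C(O)CCO[Si](C)(C)C(C)(C)C | intermediate
8 | (±)-tributyl[({5-[(tert-butyldimethylsilyl)oxy]-2-methylpent-1-en-3-yl}oxy)methyl]stannane | C=C(C)C(CCO[Si](C)(C)C(C)(C)C)OC[Sn](CCCC)(CCCC)CCCC | intermediate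
9 | lithiomethyl ether from 8 (α-alkoxymethyllithium) | C=C(C)C(CCO[Si](C)(C)C(C)(C)C)OC[Li] | intermediate
10 | (Z)-6-[(tert-butyldimethylsilyl)oxy]-3-methylhex-3-en-1-ol | OCC/C(C)=C\CCO[Si](C)(C)C(C)(C)C | intermediate
11 | (Z)-6-[(tert-butyldimethylsilyl)oxy]-3-methylhex-3-enal | O=CC/C(C)=C\CCO[Si](C)(C)C(C)(C)C | intermediate
12 | (9S)-Morita–Baylis–Hillman alcohol: enone 5 with the (1S,3Z)-6-silyloxy-1-hydroxy-3-methylhex-3-enyl group on C10 | O=C1C(=C[C@@H](CC1)[C@@H](C)C(=O)N2[C@@H](Cc3ccccc3)COC2=O)[C@@H](O)C/C(C)=C\CCO[Si](C)(C)C(C)(C)C | intermediate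
13 | bis-silylated enol ether: C11 trimethylsilyl enol ether and C9 trimethylsilyl ether with the propenyl group on C1 (E/Z at propenyl) | C[Si](C)(C)OC1=C([C@@H](O[Si](C)(C)C)C/C(C)=C\CCO[Si](C)(C)C(C)(C)C)[C@@H](C=CC)[C@@H](CC1)[C@@H](C)C(=O)N2[C@@H](Cc3ccccc3)COC2=O | intermediate
14 | cyclohexanone with C1 propenyl and C10 (9S)-hydroxyalkyl cis to each other and C14 imide side chain trans to C1 propenyl (E/Z at propenyl) | O=C1CC[C@@H]([C@@H](C)C(=O)N2[C@@H](Cc3ccccc3)COC2=O)[C@H](C=CC)[C@@H]1[C@@H](O)C/C(C)=C\CCO[Si](C)(C)C(C)(C)C | intermediate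
15 | cis-fused 2-vinyl hexahydroisobenzofuran-4-one, C11 ketone (C2 epimers) | O=C1CC[C@@H]([C@@H](C)C(=O)N3[C@@H](Cc4ccccc4)COC3=O)[C@H]2[C@@H]1[C@H](C/C(C)=C\CCO[Si](C)(C)C(C)(C)C)OC2C=C | intermediate
16 | C11 tertiary alcohol, methyl cis to H10 (C2 epimers) | O[C@]1(C)CC[C@@H]([C@@H](C)C(=O)N3[C@@H](Cc4ccccc4)COC3=O)[C@H]2[C@@H]1[C@H](C/C(C)=C\CCO[Si](C)(C)C(C)(C)C)OC2C=C | intermediate
17 | C11 acetate of 16 (C2 epimers) | CC(=O)O[C@]1(C)CC[C@@H]([C@@H](C)C(=O)N3[C@@H](Cc4ccccc4)COC3=O)[C@H]2[C@@H]1[C@H](C/C(C)=C\CCO[Si](C)(C)C(C)(C)C)OC2C=C | intermediate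
18 | C3 methyl ketone before equilibration (C2 epimers) | CC(=O)O[C@]1(C)CC[C@@H]([C@@H](C)C(=O)N3[C@@H](Cc4ccccc4)COC3=O)[C@H]2[C@@H]1[C@H](C/C(C)=C\CCO[Si](C)(C)C(C)(C)C)OC2C(C)=O | intermediate
19 | C3 methyl ketone with the acetyl group on C2 trans to C1–C14 and cis to the C9 chain | CC(=O)O[C@]1(C)CC[C@@H]([C@@H](C)C(=O)N3[C@@H](Cc4ccccc4)COC3=O)[C@H]2[C@@H]1[C@H](C/C(C)=C\CCO[Si](C)(C)C(C)(C)C)O[C@@H]2C(C)=O | intermediate
20 | primary alcohol (C4–OH) from 19 | CC(=O)O[C@]1(C)CC[C@@H]([C@@H](C)C(=O)N3[C@@H](Cc4ccccc4)COC3=O)[C@H]2[C@@H]1[C@H](C/C(C)=C\CCO)O[C@@H]2C(C)=O | intermediate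
21 | primary iodide (C4–I), substrate of the key step | CC(=O)O[C@]1(C)CC[C@@H]([C@@H](C)C(=O)N3[C@@H](Cc4ccccc4)COC3=O)[C@H]2[C@@H]1[C@H](C/C(C)=C\CCI)O[C@@H]2C(C)=O | intermediate
22 | nine-membered tertiary carbinol with the imide still attached (formed as its samarium alkoxide; drawn as the free alcohol) | CC(=O)O[C@]1(C)CC[C@@H]([C@@H](C)C(=O)N4[C@@H](Cc5ccccc5)COC4=O)[C@H]3[C@@H]1[C@@H]1C/C(C)=C\CC[C@](C)(O)[C@H]3O1 | intermediate
23 | target lactone CNP0332402.2 | CC(=O)O[C@]1(C)CC[C@@H]2[C@H]3[C@@H]1[C@@H]1C/C(C)=C\CC[C@](C)(OC(=O)[C@@H]2C)[C@H]3O1 | target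

**Count**

Total steps: 17. Longest linear sequence: 13 steps (steps 1–4, then 9–17; the branch 5–8, 9–17 is equally long).

**Steps most likely to fail**

1. Step 17. Ketyl formation at the α-alkoxy ketone (opening of the tetrahydrofuran or simple reduction) may outrun iodide reduction, the alkylsamarium may be protonated before the slow nine-membered closure, or the carbanion may attack the other carbonyl face. The fallback sets out from alcohol 20 and comes back at 22, then 23. Dess–Martin oxidation of 20 gives keto aldehyde F1. Low-valent titanium (TiCl3(DME)1.5, Zn–Cu, DME, high dilution; McMurry-type pinacol coupling stopped at the diol) joins C3 and C4 to give 3,4-diol F2. 1,1′-Thiocarbonyldiimidazole converts only the secondary C4 hydroxyl into imidazolylthiocarbonate F3. Barton–McCombie reduction (Bu3SnH, AIBN, toluene, 80 °C) then gives carbinol 22, and DBU or NaHMDS in THF triggers the acyl transfer to 23.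

2. Step 9. Phosphine addition next to the C14 substituent may be slow, catalyst control over C9 may be poor in the mismatched sense, and aldehyde 11 may drift into conjugation. The fallback sets out from enone 5 and comes back at 12. Iodine and pyridine in CH2Cl2 give 2-iodoenone F4. A Nozaki–Hiyama–Kishi coupling of F4 with 11 (CrCl2, NiCl2 cat., chiral sulfonamide ligand, THF) then gives 12; any C9 epimer is a diastereomer and should be separable.

3. Step 11. Palladium may dehydrogenate the ketone, β-hydride elimination may go toward C2 to give an enol ether, or C10 may epimerise before ring closure. The fallback sets out from hydroxy ketone 14 and comes back at 15. N-(Phenylseleno)phthalimide with catalytic camphorsulfonic acid (CH2Cl2, 0 °C) effects 5-exo selenoetherification to selenide F5. Oxidation with NaIO4/NaHCO3 and selenoxide syn-elimination away from the ring oxygen then give 15.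

**Further compounds**

F1 | step 17 | keto aldehyde (C4 aldehyde, C3 methyl ketone) from 20 | CC(=O)O[C@]1(C)CC[C@@H]([C@@H](C)C(=O)N3[C@@H](Cc4ccccc4)COC3=O)[C@H]2[C@@H]1[C@H](C/C(C)=C\CC=O)O[C@@H]2C(C)=O
F2 | step 17 | nine-membered 3,4-diol with the imide retained (C4 epimers) | CC(=O)O[C@]1(C)CC[C@@H]([C@@H](C)C(=O)N4[C@@H](Cc5ccccc5)COC4=O)[C@H]3[C@@H]1[C@@H]1C/C(C)=C\CC(O)[C@](C)(O)[C@H]3O1
F3 | step 17 | C4 O-(imidazol-1-ylthiocarbonyl) derivative of F2 (C4 epimers) | CC(=O)O[C@]1(C)CC[C@@H]([C@@H](C)C(=O)N4[C@@H](Cc5ccccc5)COC4=O)[C@H]3[C@@H]1[C@@H]1C/C(C)=C\CC(OC(=S)n2ccnc2)[C@](C)(O)[C@H]3O1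
F4 | step 9 | 2-iodoenone from 5 | O=C1C(I)=C[C@@H](CC1)[C@@H](C)C(=O)N1[C@@H](Cc2ccccc2)COC1=O
F5 | step 11 | cis-fused tetrahydrofuran with a 1-(phenylselanyl)ethyl group on C2 (C2 and C3 epimers) | O=C1CC[C@@H]([C@@H](C)C(=O)N3[C@@H](Cc4ccccc4)COC3=O)[C@H]2[C@@H]1[C@H](C/C(C)=C\CCO[Si](C)(C)C(C)(C)C)OC2C(C)[Se]c1ccccc1
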